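The oxolane ring is cut at O1–C5 and C3–C4. This leaves a three-atom unit O1–C2(aryl)–C3 and a two-atom unit C4–C5. The feature exploited is that C5 is an unsubstituted CH2 next to C4, whose side chain begins at an oxidised carbon (C7'). C4–C5 therefore maps onto an acrylate, and the one-carbon arm on C3 can be masked as a vinyl group. A formal (3+2) cycloaddition of an enantiopure 2-aryl-3-vinyloxirane with tert-butyl acrylate, catalysed by zerovalent palladium, builds the ring in one operation and is stereoconvergent at C3. An epimerising lactonisation then enforces the 3,4-cis relationship, and the lactone takes up the second aryl group.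

Key step: step 3

Remark: the discussion uses the locants of the target oxolane (O1, C2 aryl, C3 CH2OH, C4 side chain, C5 CH2; C9 = hydroxymethyl carbon, C7' = carbinol carbon), while systematic names keep their own numbering. The target SMILES is read as (2S,3R,4R,7'S), with 2,3-trans and 3,4-cis substituents.

Step 1
Reactants: 1 4-(benzyloxy)-3-methoxybenzaldehyde; 2 diethyl allylphosphonate
Product: 4 (E)-1-[4-(benzyloxy)-3-methoxyphenyl]buta-1,3-diene, via lithiated allylphosphonate 3 (not isolated)
Conditions: 2, n-BuLi, THF, −78 °C; HMPA; then 1, −78 °C to rt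
Reagents that add atoms: none
Why: Horner–Wadsworth–Emmons olefination through the α-carbon of the lithiated allylphosphonate, in which HMPA promotes equilibration and elimination of the adduct so that the terminal (E)-diene should result.

Step 2
Reactants: 4 (E)-1-[4-(benzyloxy)-3-methoxyphenyl]buta-1,3-diene
Product: 5 (2R,3R)-2-[4-(benzyloxy)-3-methoxyphenyl]-3-ethenyloxirane
Conditions: D-fructose-derived Shi ketone (30 mol %), 2KHSO5·KHSO4·K2SO4 (Oxone), K2CO3, Bu4NHSO4 (cat.), MeCN–CH2(OMe)2, aq. Na2B4O7–Na2EDTA buffer (pH about 10.5), −10 to 0 °C; cold extraction, Et3N-washed silica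
Reagents that add atoms: potassium peroxymonosulfate [K+].[O-]S(=O)(=O)OO
Why: Shi asymmetric epoxidation, in which the chiral dioxirane reacts through a spiro transition state with the trans-disubstituted styrenyl C=C far faster than with the terminal vinyl group, and the D-fructose-derived ketone should deliver the (R,R)-oxirane that fixes C2 of the target.

Step 3
Reactants: 5 (2R,3R)-2-[4-(benzyloxy)-3-methoxyphenyl]-3-ethenyloxirane; 6 tert-butyl acrylate
Product: 7 tert-butyl (4S,5S)-5-[4-(benzyloxy)-3-methoxyphenyl]-4-ethenyloxolane-3-carboxylate (both epimers at the ester-bearing carbon)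
Conditions: Pd2(dba)3·CHCl3 (2.5 mol %), P(4-FC6H4)3 (15 mol %), Bu4NCl (20 mol %), 6 (5 equiv), BHT (trace), THF, 0 °C to rt, slow addition of 5
Reagents that add atoms: none
Why: Zerovalent palladium ionises the allylic C3–O bond of 5 with inversion to a zwitterionic η3-allylpalladium alkoxide in which C2 is untouched, the alkoxide O1 adds to the CH2 terminus of 6 (oxa-Michael addition, O1–C5 bond), and the resulting ester enolate carbon C4 attacks the internal allyl terminus C3 on the face away from the metal (C3–C4 bond) with release of the catalyst. The closest known reaction type is the palladium-catalysed formal (3+2) cycloaddition of vinyloxiranes, vinylaziridines and vinylcyclopropanes with Michael acceptors, a family that includes mono-activated enones and acrylates. The single ring formed, the oxolane, closes in the second event as a 5-exo allylic alkylation in which the allyl remainder stays outside the ring and becomes the vinyl group, and this mode is preferred over 7-endo attack at the allyl CH2 terminus. C3 is controlled by C2: double inversion means net retention and hence the 2,3-trans product from the trans-oxirane, and because the allyl unit ends in a CH2 group its two faces interconvert by η3–η1–η3 slippage (assisted by chloride), so that cis-oxirane or a mismatched complex should be funnelled through the lower transition state, in which the C2 aryl group points away from both the metal and the allyl chain. C4 is formed without useful control (the 3,4-trans ester should prevail), which is accepted because this centre stays epimerisable and is corrected in step 5. The step needs 1,4- rather than 1,2-addition of the alkoxide and capture of the zwitterion before hydride shift or oligomerisation, which the bulky tert-butyl ester, the excess of 6 and the slow addition of 5 should secure.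

Step 4
Reactants: 7 tert-butyl (4S,5S)-5-[4-(benzyloxy)-3-methoxyphenyl]-4-ethenyloxolane-3-carboxylate
Product: 9 tert-butyl (4R,5S)-5-[4-(benzyloxy)-3-methoxyphenyl]-4-(hydroxymethyl)oxolane-3-carboxylate (both epimers at the ester-bearing carbon), via aldehyde 8 (not isolated)
Conditions: OsO4 (2 mol %), NaIO4, 2,6-lutidine, 1,4-dioxane–H2O, rt; extraction; then NaBH4, MeOH, 0 °C
Reagents that add atoms: osmium tetroxide O=[Os](=O)(=O)=O (oxygen carrier); sodium periodate [Na+].[O-]I(=O)(=O)=O (terminal oxygen source)
Why: Lemieux–Johnson cleavage of the only C=C bond followed by borohydride reduction turns the vinyl group into the C9 hydroxymethyl group, and the lutidine buffer together with immediate reduction should keep the α-stereocentre C3 of aldehyde 8 intact.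

Step 5
Reactants: 9 tert-butyl (4R,5S)-5-[4-(benzyloxy)-3-methoxyphenyl]-4-(hydroxymethyl)oxolane-3-carboxylate
Product: 10 (1R,5R,6S)-6-[4-(benzyloxy)-3-methoxyphenyl]-3,7-dioxabicyclo[3.3.0]octan-2-one (cis-fused; aryl exo)
Conditions: KOt-Bu (0.3 equiv), THF, 0 °C to rt; AcOH quench
Reagents that add atoms: none
Why: Base-catalysed epimerisation and lactonisation under thermodynamic control, in which C4 equilibrates through the ester enolate and only the 3,4-cis epimer can close the unstrained cis-fused γ-lactone with loss of tert-butanol, so that both epimers should drain into 10 and C4 is set by C3.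

Step 6
Reactants: 11 4-bromo-2-methoxyphenol
Product: 12 1-(benzyloxy)-4-bromo-2-methoxybenzene
Conditions: BnBr, K2CO3, DMF, rt
Reagents that add atoms: benzyl bromide BrCc1ccccc1
Why: Williamson ether synthesis on the phenoxide gives a benzyl ether that tolerates organolithium chemistry and creates no stereocentre.

Step 7
Reactants: 12 1-(benzyloxy)-4-bromo-2-methoxybenzene; 10 (1R,5R,6S)-6-[4-(benzyloxy)-3-methoxyphenyl]-3,7-dioxabicyclo[3.3.0]octan-2-one
Product: 14 [4-(benzyloxy)-3-methoxyphenyl][(3R,4R,5S)-5-[4-(benzyloxy)-3-methoxyphenyl]-4-(hydroxymethyl)oxolan-3-yl]methanone, via aryllithium 13 (not isolated)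
Conditions: 12, n-BuLi, THF, −78 °C; then 10, THF, −78 °C; sat. aq. NH4Cl at −78 °C
Reagents that add atoms: none
Why: Bromine–lithium exchange and single 1,2-addition of the aryllithium to the γ-lactone, whose tetrahedral lithium adduct persists at −78 °C and so blocks a second addition, while the cold neutral quench should spare the epimerisable C4 centre.

Step 8
Reactants: 14 [4-(benzyloxy)-3-methoxyphenyl][(3R,4R,5S)-5-[4-(benzyloxy)-3-methoxyphenyl]-4-(hydroxymethyl)oxolan-3-yl]methanone
Product: 15 (S)-[4-(benzyloxy)-3-methoxyphenyl][(3R,4R,5S)-5-[4-(benzyloxy)-3-methoxyphenyl]-4-(hydroxymethyl)oxolan-3-yl]methanol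
Conditions: LiBH(s-Bu)3 (2.5 equiv), THF, −78 °C; sat. aq. NH4Cl
Reagents that add atoms: none
Why: Felkin–Anh-controlled hydride reduction, in which the C4–H bond lies near the aryl group and the bulky borohydride should attack the carbonyl face on the C5H2 side, anti to the branched C3 carbon with its cis hydroxymethyl arm, which gives the (7'S)-alcohol.

Step 9
Reactants: 15 di-O-benzyl derivative of the target
Product: 16 target
Conditions: H2 (1 atm), 10 % Pd/C, EtOAc–EtOH, rt, stopped at full conversion
Reagents that add atoms: none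
Why: Catalytic hydrogenolysis of the two aryl benzyl ethers, which under neutral conditions at 1 atm are cleaved much faster than the secondary benzylic alcohol or the cyclic benzylic ether, so that no stereocentre is touched.

Compound list
1 | 4-(benzyloxy)-3-methoxybenzaldehyde | COc1cc(C=O)ccc1OCc1ccccc1 | starting material
2 | diethyl allylphosphonate | C=CCP(=O)(OCC)OCC | starting material
3 | α-lithiated diethyl allylphosphonate | [Li]C(C=C)P(=O)(OCC)OCC | intermediate
4 | (E)-1-[4-(benzyloxy)-3-methoxyphenyl]buta-1,3-diene | C=C/C=C/c1ccc(OCc2ccccc2)c(OC)c1 | intermediate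
5 | (2R,3R)-2-[4-(benzyloxy)-3-methoxyphenyl]-3-ethenyloxirane | O1[C@H](c2ccc(OCc3ccccc3)c(OC)c2)[C@H]1C=C | intermediate
6 | tert-butyl acrylate | C=CC(=O)OC(C)(C)C | starting material
7 | tert-butyl (4S,5S)-5-[4-(benzyloxy)-3-methoxyphenyl]-4-ethenyloxolane-3-carboxylate, both epimers at the ester-bearing carbon (centre left open in the SMILES) | CC(C)(C)OC(=O)C1CO[C@H](c2ccc(OCc3ccccc3)c(OC)c2)[C@H]1C=C | intermediate
8 | tert-butyl (4S,5S)-5-[4-(benzyloxy)-3-methoxyphenyl]-4-formyloxolane-3-carboxylate, both epimers at the ester-bearing carbon | CC(C)(C)OC(=O)C1CO[C@H](c2ccc(OCc3ccccc3)c(OC)c2)[C@H]1C=O | intermediate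
9 | tert-butyl (4R,5S)-5-[4-(benzyloxy)-3-methoxyphenyl]-4-(hydroxymethyl)oxolane-3-carboxylate, both epimers at the ester-bearing carbon | CC(C)(C)OC(=O)C1CO[C@H](c2ccc(OCc3ccccc3)c(OC)c2)[C@H]1CO | intermediate
10 | (1R,5R,6S)-6-[4-(benzyloxy)-3-methoxyphenyl]-3,7-dioxabicyclo[3.3.0]octan-2-one | O=C1[C@H]2CO[C@H](c3ccc(OCc4ccccc4)c(OC)c3)[C@H]2CO1 | intermediate
11 | 4-bromo-2-methoxyphenol | COc1cc(Br)ccc1O | starting material
12 | 1-(benzyloxy)-4-bromo-2-methoxybenzene | COc1cc(Br)ccc1OCc1ccccc1 | intermediate
13 | [4-(benzyloxy)-3-methoxyphenyl]lithium | [Li]c1ccc(OCc2ccccc2)c(OC)c1 | intermediate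
14 | [4-(benzyloxy)-3-methoxyphenyl][(3R,4R,5S)-5-[4-(benzyloxy)-3-methoxyphenyl]-4-(hydroxymethyl)oxolan-3-yl]methanone | O=C(c1ccc(OCc2ccccc2)c(OC)c1)[C@H]1CO[C@H](c2ccc(OCc3ccccc3)c(OC)c2)[C@H]1CO | intermediate
15 | (S)-[4-(benzyloxy)-3-methoxyphenyl][(3R,4R,5S)-5-[4-(benzyloxy)-3-methoxyphenyl]-4-(hydroxymethyl)oxolan-3-yl]methanol | COc1cc([C@@H](O)[C@H]2CO[C@H](c3ccc(OCc4ccccc4)c(OC)c3)[C@H]2CO)ccc1OCc1ccccc1 | intermediate
16 | (S)-(4-hydroxy-3-methoxyphenyl)[(3R,4R,5S)-5-(4-hydroxy-3-methoxyphenyl)-4-(hydroxymethyl)oxolan-3-yl]methanol | COc1cc([C@@H](O)[C@H]2CO[C@H](c3ccc(O)c(OC)c3)[C@H]2CO)ccc1O | target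

Total step count: 9. Longest linear sequence: 8 (steps 1 to 5 and 7 to 9).

Steps most likely to fail

**Step 3.**
- What may go wrong: the zwitterionic allylpalladium alkoxide may isomerise by hydride shift, or add to a second allyl unit, faster than it adds to the mono-activated acrylate. The hard ester enolate may also start anionic polymerisation of 6 instead of closing the ring.
- The fallback sets out from 5 and comes back at 10. The acceptor is changed to freshly distilled dimethyl methylidenemalonate, a doubly activated alkene of the classical partner class. The oxa-Michael step then becomes fast and a soft malonate anion closes the ring.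
- Pd(PPh3)4 in THF at rt should give dimethyl (4S,5S)-5-[4-(benzyloxy)-3-methoxyphenyl]-4-ethenyloxolane-3,3-dicarboxylate F1, which has no stereocentre at C4.
- Lemieux–Johnson cleavage as in step 4 gives dimethyl (4S,5S)-5-[4-(benzyloxy)-3-methoxyphenyl]-4-formyloxolane-3,3-dicarboxylate F2.
- NaBH4 reduction is followed by spontaneous lactonisation onto the ester that is cis to the new hydroxymethyl group. This gives methyl (1R,5R,6S)-6-[4-(benzyloxy)-3-methoxyphenyl]-2-oxo-3,7-dioxabicyclo[3.3.0]octane-1-carboxylate F3.
- Krapcho demethoxycarbonylation (LiCl, wet DMSO, 130 °C) then leads to 10, because the lactone enolate can be protonated only to the cis-fused bicycle.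

**Step 2.**
- What may go wrong: the oxirane is both benzylic (electron-rich aryl) and allylic, so solvolytic ring opening in the aqueous buffer, over-oxidation of the remaining vinyl group and losses on silica may erode the material.
- The fallback sets out from 1 and comes back at 7. It avoids water by an asymmetric chloroallylboration. (Z)-(γ-Chloroallyl)diisopinocampheylborane is made at −95 °C from allyl chloride, LiN(c-C6H11)2 and (−)-Ipc2BOMe with BF3·OEt2.
- This borane adds to 1 to give the syn-chlorohydrin (1R,2R)-1-[4-(benzyloxy)-3-methoxyphenyl]-2-chlorobut-3-en-1-ol F4.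
- DBU in CH2Cl2 closes it to the cis-oxirane (2R,3S)-2-[4-(benzyloxy)-3-methoxyphenyl]-3-ethenyloxirane F5.
- F5 has the C2 configuration of 5 and differs only at the allylic carbon that is ionised, so under the conditions of step 3 with 6 it should converge on 7.

**Step 8.**
- What may go wrong: facial selectivity may be poor, the reduction may stall through ring–chain tautomerism once the free hydroxyl group is deprotonated, and the alkoxide may cause epimerisation at C4 before hydride transfer.
- The fallback sets out from 14 and comes back at 15. It replaces substrate control on the free hydroxy ketone by catalyst control on a locked open-chain ketone.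
- TBSCl and imidazole in CH2Cl2 at 0 °C give [4-(benzyloxy)-3-methoxyphenyl][(3R,4R,5S)-5-[4-(benzyloxy)-3-methoxyphenyl]-4-[(tert-butyldimethylsilyloxy)methyl]oxolan-3-yl]methanone F6.
- Corey–Bakshi–Shibata reduction with the methyl oxazaborolidine (enantiomer chosen for the C7' configuration of F7) and BH3·SMe2 is matched with the Felkin–Anh preference. It should give the (S)-carbinol silyl ether F7.
- Bu4NF in THF then removes the silyl group to give 15.

Further compounds
F1 | step 3 | dimethyl (4S,5S)-5-[4-(benzyloxy)-3-methoxyphenyl]-4-ethenyloxolane-3,3-dicarboxylate | COC(=O)C1(C(=O)OC)CO[C@H](c2ccc(OCc3ccccc3)c(OC)c2)[C@H]1C=C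
F2 | step 3 | dimethyl (4S,5S)-5-[4-(benzyloxy)-3-methoxyphenyl]-4-formyloxolane-3,3-dicarboxylate | COC(=O)C1(C(=O)OC)CO[C@H](c2ccc(OCc3ccccc3)c(OC)c2)[C@H]1C=O
F3 | step 3 | methyl (1R,5R,6S)-6-[4-(benzyloxy)-3-methoxyphenyl]-2-oxo-3,7-dioxabicyclo[3.3.0]octane-1-carboxylate | O=C1[C@@]2(C(=O)OC)CO[C@H](c3ccc(OCc4ccccc4)c(OC)c3)[C@H]2CO1
F4 | step 2 | (1R,2R)-1-[4-(benzyloxy)-3-methoxyphenyl]-2-chlorobut-3-en-1-ol | O[C@H](c1ccc(OCc2ccccc2)c(OC)c1)[C@H](Cl)C=C
F5 | step 2 | (2R,3S)-2-[4-(benzyloxy)-3-methoxyphenyl]-3-ethenyloxirane | O1[C@H](c2ccc(OCc3ccccc3)c(OC)c2)[C@@H]1C=C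
F6 | step 8 | [4-(benzyloxy)-3-methoxyphenyl][(3R,4R,5S)-5-[4-(benzyloxy)-3-methoxyphenyl]-4-[(tert-butyldimethylsilyloxy)methyl]oxolan-3-yl]methanone | O=C(c1ccc(OCc2ccccc2)c(OC)c1)[C@H]1CO[C@H](c2ccc(OCc3ccccc3)c(OC)c2)[C@H]1CO[Si](C)(C)C(C)(C)C
F7 | step 8 | (S)-[4-(benzyloxy)-3-methoxyphenyl][(3R,4R,5S)-5-[4-(benzyloxy)-3-methoxyphenyl]-4-[(tert-butyldimethylsilyloxy)methyl]oxolan-3-yl]methanol | COc1cc([C@@H](O)[C@H]2CO[C@H](c3ccc(OCc4ccccc4)c(OC)c3)[C@H]2CO[Si](C)(C)C(C)(C)C)ccc1OCc1ccccc1
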